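Ring A is built, not functionalised. Its pattern (C1 acyl, C2 OMe, C3 prenyl, C4 OH, C5–H and C6–H) maps onto a 2-prenyl-1,1-dimethoxy-3-silyloxybutadiene (C2–C5) and a terminal ynone (C1, C6) that already carries the three-carbon chain and ring B, with the β-oxygen held as a silyl ether. One Diels–Alder benzannulation forms C1–C2 and C5–C6, aromatises by loss of methanol and delivers the C2 methyl ether and the C4 silyl ether already differentiated. The diene comes from an orthoester via its ketene acetal, the ynone from an aldol on the ring B aldehyde. Selective desilylation, oxidation to the β-diketone and fluoride finish the synthesis.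

Key step: step 10

Assumption: the target is treated as the diketo tautomer drawn; the free β-diketone will equilibrate with its chelated enol, which is the same compound.

Step 1
Reactants: 1 5-bromo-2-methylpent-2-ene; 2 tetramethyl orthocarbonate
Product: 4 1,1,1-trimethoxy-5-methylhex-4-ene, via (4-methylpent-3-en-1-yl)magnesium bromide 3 (not isolated)
Conditions: Mg, THF, 40 °C; then 2 (3 equiv), reflux; cold H2O work-up
Reagents that add atoms: none
Why: Grignard substitution of one methoxide of an orthocarbonate is a direct orthoester synthesis, chosen because an ester enolate is alkylated on carbon and so gives no clean entry to a ketene dimethyl acetal, and the excess of 2 keeps a second substitution to the ketal minor.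

Step 2
Reactants: 4 1,1,1-trimethoxy-5-methylhex-4-ene
Product: 5 1,1-dimethoxy-5-methylhexa-1,4-diene
Conditions: TMSOTf, i-Pr2NEt, CH2Cl2, −20 → 25 °C; pentane, filter, distil
Reagents that add atoms: none
Why: Dealcoholation of an orthoester to a ketene acetal: the silyl triflate ionises 4 to the dimethoxycarbenium ion and the hindered amine removes a proton from the only α-CH2, the counterpart of the Lewis acid/amine acetal-to-enol-ether elimination, under conditions that leave the trisubstituted alkene untouched.

Step 3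
Reactants: 5 1,1-dimethoxy-5-methylhexa-1,4-diene; 6 acetyl chloride
Product: 7 4,4-dimethoxy-3-(3-methylbut-2-en-1-yl)but-3-en-2-one
Conditions: Et3N, Et2O, −20 → 25 °C (6 added last)
Reagents that add atoms: none
Why: C-Acylation of a ketene acetal by an acid chloride: the nucleophilic β-carbon attacks the acyl group and Et3N removes the now doubly activated C–H before chloride can demethylate the cation, restoring the ketene acetal as a stable push–pull alkene.

Step 4
Reactants: 7 4,4-dimethoxy-3-(3-methylbut-2-en-1-yl)but-3-en-2-one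
Product: 8 tert-butyl{[4,4-dimethoxy-3-(3-methylbut-2-en-1-yl)buta-1,3-dien-2-yl]oxy}dimethylsilane
Conditions: TBSOTf, Et3N, Et2O, 0 °C; pentane, filter, used crude
Reagents that add atoms: tert-butyldimethylsilyl trifluoromethanesulfonate, CC(C)(C)[Si](C)(C)OS(=O)(=O)C(F)(F)F
Why: Silyl enol ether formation by soft enolisation: the electron-rich carbonyl oxygen is silylated and Et3N removes a CH3 proton, the only α-hydrogens present since C3 is fully substituted, which gives the cross-conjugated 3-silyloxy diene.

Step 5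
Reactants: 9 4-hydroxybenzaldehyde; 10 1-bromo-3-methylbut-2-ene (prenyl bromide)
Product: 11 4-hydroxy-3-(3-methylbut-2-en-1-yl)benzaldehyde
Conditions: KOH, H2O, 25 °C; then dilute HCl
Reagents that add atoms: none
Why: ortho-C-Alkylation of a phenoxide in water, where hydrogen bonding shields oxygen and the para position is blocked by the formyl group, is a known direct prenylation whose product is separated from the O-prenyl ether and recovered 9.

Step 6
Reactants: 11 4-hydroxy-3-(3-methylbut-2-en-1-yl)benzaldehyde
Product: 12 3-(3-methylbut-2-en-1-yl)-4-[(triisopropylsilyl)oxy]benzaldehyde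
Conditions: TIPSCl, imidazole, DMF, 25 °C
Reagents that add atoms: chlorotriisopropylsilane, CC(C)[Si](Cl)(C(C)C)C(C)C
Why: Imidazole-mediated O-silylation of a phenol, with TIPS chosen for ring B because an aryl TIPS ether should survive the mildly basic methanolic alkyne desilylation of step 9 better than an aryl TBS ether.

Step 7
Reactants: 13 4-(trimethylsilyl)but-3-yn-2-one; 12 3-(3-methylbut-2-en-1-yl)-4-[(triisopropylsilyl)oxy]benzaldehyde
Product: 15 rac-5-hydroxy-5-{3-(3-methylbut-2-en-1-yl)-4-[(triisopropylsilyl)oxy]phenyl}-1-(trimethylsilyl)pent-1-yn-3-one, via lithium 4-(trimethylsilyl)but-1-en-3-yn-2-olate 14 (not isolated)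
Conditions: LiN(i-Pr)2, THF, −78 °C; then 12; AcOH quench at −78 °C
Reagents that add atoms: none
Why: Directed aldol addition of the kinetic enolate of a methyl ketone (no other α-hydrogens) to a non-enolisable aldehyde, quenched cold against retro-aldol, forms the carbinol centre as a racemate, which is sufficient because this centre is oxidised away in step 12.

Step 8
Reactants: 15 rac-5-hydroxy-5-{3-(3-methylbut-2-en-1-yl)-4-[(triisopropylsilyl)oxy]phenyl}-1-(trimethylsilyl)pent-1-yn-3-one
Product: 16 rac-5-{3-(3-methylbut-2-en-1-yl)-4-[(triisopropylsilyl)oxy]phenyl}-5-[(triethylsilyl)oxy]-1-(trimethylsilyl)pent-1-yn-3-one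
Conditions: TESOTf, 2,6-lutidine, CH2Cl2, −78 °C
Reagents that add atoms: triethylsilyl trifluoromethanesulfonate, CC[Si](CC)(CC)OS(=O)(=O)C(F)(F)F
Why: O-Silylation with a silyl triflate and a hindered pyridine is fast and non-basic, so retro-aldol and oxa-Michael closure are avoided, and it masks the hydroxyl that would otherwise protonate the ketene acetal diene or cyclise onto the ynone.

Step 9
Reactants: 16 rac-5-{3-(3-methylbut-2-en-1-yl)-4-[(triisopropylsilyl)oxy]phenyl}-5-[(triethylsilyl)oxy]-1-(trimethylsilyl)pent-1-yn-3-one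
Product: 17 rac-5-{3-(3-methylbut-2-en-1-yl)-4-[(triisopropylsilyl)oxy]phenyl}-5-[(triethylsilyl)oxy]pent-1-yn-3-one
Conditions: Na2B4O7·10H2O (cat.), MeOH/THF/H2O, 25 °C, short reaction time; used at once
Reagents that add atoms: none
Why: Protodesilylation of an alkynylsilane conjugated to a ketone is exceptionally easy and proceeds with dilute methanolic borate, a pH at which the secondary TES ether and the aryl TIPS ether should persist and methanol should not add to the ynone in the short time needed.

Step 10
Reactants: 17 rac-5-{3-(3-methylbut-2-en-1-yl)-4-[(triisopropylsilyl)oxy]phenyl}-5-[(triethylsilyl)oxy]pent-1-yn-3-one; 8 tert-butyl{[4,4-dimethoxy-3-(3-methylbut-2-en-1-yl)buta-1,3-dien-2-yl]oxy}dimethylsilane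
Product: 19 rac-1-{4-[(tert-butyldimethylsilyl)oxy]-2-methoxy-3-(3-methylbut-2-en-1-yl)phenyl}-3-{3-(3-methylbut-2-en-1-yl)-4-[(triisopropylsilyl)oxy]phenyl}-3-[(triethylsilyl)oxy]propan-1-one, via cyclohexadiene adduct 18 (not isolated)
Conditions: 8 (2 equiv), toluene, 25 → 80 °C; then silica gel, CH2Cl2, 25 °C
Reagents that add atoms: none
Why: The CH2 terminus of diene 8, made nucleophilic by the silyloxy and the two methoxy groups acting together, attacks the unsubstituted alkyne carbon of 17 while the acetal carbon bonds to the carbonyl-bearing alkyne carbon, either concertedly or through a short-lived allenolate/dimethoxycarbenium zwitterion that collapses, to give 1,4-cyclohexadiene 18. In 18 the C(OMe)2 and CH2 carbons face each other across the ring, so 1,4-elimination of methanol aromatises it, leaving one OMe at C2 and turning the silyl enol ether into the C4 aryl silyl ether with the prenyl group between them. The closest known reaction type is the Diels–Alder benzannulation of 1,1-dimethoxy-3-silyloxybutadienes with acetylenic ketones and esters, which gives 2-methoxy-4-silyloxyaryl carbonyl compounds. Ring A is closed by an intermolecular [4+2] cycloaddition that forms C1–C2 and C5–C6 (if stepwise, Michael addition followed by six-membered ring closure of the allenolate onto the oxocarbenium carbon). No stereocentre is created; the racemic carbinol carbon of the side chain is a spectator that is oxidised later. The step needs regioselectivity (acyl ortho to OMe and para to OSi) and chemoselectivity (ynone over the prenyl alkenes), both secured by the polarity match between the nucleophilic CH2 terminus and the electrophilic β-carbon of the terminal ynone, by the inertness of unactivated trisubstituted alkenes, and by the silyl ether on the β-oxygen, which keeps any acidic OH or 1,3-diketone away from the ketene acetal.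

Step 11
Reactants: 19 rac-1-{4-[(tert-butyldimethylsilyl)oxy]-2-methoxy-3-(3-methylbut-2-en-1-yl)phenyl}-3-{3-(3-methylbut-2-en-1-yl)-4-[(triisopropylsilyl)oxy]phenyl}-3-[(triethylsilyl)oxy]propan-1-one
Product: 20 rac-1-{4-[(tert-butyldimethylsilyl)oxy]-2-methoxy-3-(3-methylbut-2-en-1-yl)phenyl}-3-hydroxy-3-{3-(3-methylbut-2-en-1-yl)-4-[(triisopropylsilyl)oxy]phenyl}propan-1-one
Conditions: AcOH/THF/H2O (3:1:1), 25 °C
Reagents that add atoms: none
Why: Acid-catalysed hydrolysis cleaves the secondary alkyl triethylsilyl ether much faster than the two aryl silyl ethers, whose oxygens are poorly basic, and the aqueous medium should return the benzylic alcohol rather than a benzylic ether or the dehydrated enone.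

Step 12
Reactants: 20 rac-1-{4-[(tert-butyldimethylsilyl)oxy]-2-methoxy-3-(3-methylbut-2-en-1-yl)phenyl}-3-hydroxy-3-{3-(3-methylbut-2-en-1-yl)-4-[(triisopropylsilyl)oxy]phenyl}propan-1-one
Product: 21 1-{4-[(tert-butyldimethylsilyl)oxy]-2-methoxy-3-(3-methylbut-2-en-1-yl)phenyl}-3-{3-(3-methylbut-2-en-1-yl)-4-[(triisopropylsilyl)oxy]phenyl}propane-1,3-dione
Conditions: DMP (1.2 equiv), CH2Cl2, 0 → 25 °C
Reagents that add atoms: none
Why: Dess–Martin oxidation turns the β-hydroxy ketone into the 1,3-diketone under near-neutral conditions, with only a slight excess so that the activated methylene is not oxidised further, while the prenyl alkenes and aryl silyl ethers are inert and the carbinol stereocentre disappears.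

Step 13
Reactants: 21 1-{4-[(tert-butyldimethylsilyl)oxy]-2-methoxy-3-(3-methylbut-2-en-1-yl)phenyl}-3-{3-(3-methylbut-2-en-1-yl)-4-[(triisopropylsilyl)oxy]phenyl}propane-1,3-dione
Product: 22 1-[4-hydroxy-2-methoxy-3-(3-methylbut-2-en-1-yl)phenyl]-3-[4-hydroxy-3-(3-methylbut-2-en-1-yl)phenyl]propane-1,3-dione (CNP0167758.0)
Conditions: Bu4NF, AcOH (1:1), THF, 0 °C
Reagents that add atoms: none
Why: Fluoride-induced desilylation removes both aryl silyl ethers readily because phenoxides para to a carbonyl are good leaving groups, and the acetic acid buffer keeps the medium mild so that the ortho-prenyl phenols should not cyclise to chromans and the diketone should not undergo retro-Claisen cleavage.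

Compound list
1 | 5-bromo-2-methylpent-2-ene | CC(C)=CCCBr | starting material
2 | tetramethyl orthocarbonate | COC(OC)(OC)OC | starting material
3 | (4-methylpent-3-en-1-yl)magnesium bromide | CC(C)=CCC[Mg]Br | intermediate (not isolated)
4 | 1,1,1-trimethoxy-5-methylhex-4-ene | COC(CCC=C(C)C)(OC)OC | intermediate
5 | 1,1-dimethoxy-5-methylhexa-1,4-diene | COC(OC)=CCC=C(C)C | intermediate
6 | acetyl chloride | CC(Cl)=O | starting material
7 | 4,4-dimethoxy-3-(3-methylbut-2-en-1-yl)but-3-en-2-one | CC(=O)C(CC=C(C)C)=C(OC)OC | intermediate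
8 | tert-butyl{[4,4-dimethoxy-3-(3-methylbut-2-en-1-yl)buta-1,3-dien-2-yl]oxy}dimethylsilane | C=C(O[Si](C)(C)C(C)(C)C)C(CC=C(C)C)=C(OC)OC | intermediate
9 | 4-hydroxybenzaldehyde | O=Cc1ccc(O)cc1 | starting material
10 | 1-bromo-3-methylbut-2-ene | CC(C)=CCBr | starting material
11 | 4-hydroxy-3-(3-methylbut-2-en-1-yl)benzaldehyde | O=Cc1ccc(O)c(CC=C(C)C)c1 | intermediate
12 | 3-(3-methylbut-2-en-1-yl)-4-[(triisopropylsilyl)oxy]benzaldehyde | O=Cc1ccc(O[Si](C(C)C)(C(C)C)C(C)C)c(CC=C(C)C)c1 | intermediate
13 | 4-(trimethylsilyl)but-3-yn-2-one | CC(=O)C#C[Si](C)(C)C | starting material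
14 | lithium 4-(trimethylsilyl)but-1-en-3-yn-2-olate | [Li]OC(=C)C#C[Si](C)(C)C | intermediate (not isolated)
15 | rac-5-hydroxy-5-{3-(3-methylbut-2-en-1-yl)-4-[(triisopropylsilyl)oxy]phenyl}-1-(trimethylsilyl)pent-1-yn-3-one | C[Si](C)(C)C#CC(=O)CC(O)c1ccc(O[Si](C(C)C)(C(C)C)C(C)C)c(CC=C(C)C)c1 | intermediate
16 | rac-5-{3-(3-methylbut-2-en-1-yl)-4-[(triisopropylsilyl)oxy]phenyl}-5-[(triethylsilyl)oxy]-1-(trimethylsilyl)pent-1-yn-3-one | C[Si](C)(C)C#CC(=O)CC(O[Si](CC)(CC)CC)c1ccc(O[Si](C(C)C)(C(C)C)C(C)C)c(CC=C(C)C)c1 | intermediate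
17 | rac-5-{3-(3-methylbut-2-en-1-yl)-4-[(triisopropylsilyl)oxy]phenyl}-5-[(triethylsilyl)oxy]pent-1-yn-3-one | C#CC(=O)CC(O[Si](CC)(CC)CC)c1ccc(O[Si](C(C)C)(C(C)C)C(C)C)c(CC=C(C)C)c1 | intermediate
18 | rac-1-{4-[(tert-butyldimethylsilyl)oxy]-6,6-dimethoxy-5-(3-methylbut-2-en-1-yl)cyclohexa-1,4-dien-1-yl}-3-{3-(3-methylbut-2-en-1-yl)-4-[(triisopropylsilyl)oxy]phenyl}-3-[(triethylsilyl)oxy]propan-1-one | COC1(OC)C(C(=O)CC(O[Si](CC)(CC)CC)c2ccc(O[Si](C(C)C)(C(C)C)C(C)C)c(CC=C(C)C)c2)=CCC(O[Si](C)(C)C(C)(C)C)=C1CC=C(C)C | intermediate (not isolated)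
19 | rac-1-{4-[(tert-butyldimethylsilyl)oxy]-2-methoxy-3-(3-methylbut-2-en-1-yl)phenyl}-3-{3-(3-methylbut-2-en-1-yl)-4-[(triisopropylsilyl)oxy]phenyl}-3-[(triethylsilyl)oxy]propan-1-one | COc1c(C(=O)CC(O[Si](CC)(CC)CC)c2ccc(O[Si](C(C)C)(C(C)C)C(C)C)c(CC=C(C)C)c2)ccc(O[Si](C)(C)C(C)(C)C)c1CC=C(C)C | intermediate
20 | rac-1-{4-[(tert-butyldimethylsilyl)oxy]-2-methoxy-3-(3-methylbut-2-en-1-yl)phenyl}-3-hydroxy-3-{3-(3-methylbut-2-en-1-yl)-4-[(triisopropylsilyl)oxy]phenyl}propan-1-one | COc1c(C(=O)CC(O)c2ccc(O[Si](C(C)C)(C(C)C)C(C)C)c(CC=C(C)C)c2)ccc(O[Si](C)(C)C(C)(C)C)c1CC=C(C)C | intermediate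
21 | 1-{4-[(tert-butyldimethylsilyl)oxy]-2-methoxy-3-(3-methylbut-2-en-1-yl)phenyl}-3-{3-(3-methylbut-2-en-1-yl)-4-[(triisopropylsilyl)oxy]phenyl}propane-1,3-dione | COc1c(C(=O)CC(=O)c2ccc(O[Si](C(C)C)(C(C)C)C(C)C)c(CC=C(C)C)c2)ccc(O[Si](C)(C)C(C)(C)C)c1CC=C(C)C | intermediate
22 | 1-[4-hydroxy-2-methoxy-3-(3-methylbut-2-en-1-yl)phenyl]-3-[4-hydroxy-3-(3-methylbut-2-en-1-yl)phenyl]propane-1,3-dione | COc1c(C(=O)CC(=O)c2ccc(O)c(CC=C(C)C)c2)ccc(O)c1CC=C(C)C | target

Total step count: 13 (steps 1–4 make the diene, steps 5–9 the ynone, steps 10–13 join and finish).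
Longest linear sequence: 9 steps (steps 5–13, from 4-hydroxybenzaldehyde 9).

Steps most likely to fail

1. Step 10. The hindered, very electron-rich diene may add to the ynone only once in Michael fashion without closing the ring. It may also be consumed by traces of proton sources before it reacts, or heating may eliminate triethylsilanol from the side chain of 17. Premature hydrolysis of the silyl enol ether would leave the C4 phenol free. The fallback sets out from 10 and 12 and returns at 20; it takes ring A from the aromatic pool and makes the chain by an aldol instead of a cycloaddition. 2,4-Dihydroxyacetophenone is C-prenylated with 10 (KOH, H2O, 25 °C; C3 lies between the two oxygens) to 1-[2,4-dihydroxy-3-(3-methylbut-2-en-1-yl)phenyl]ethan-1-one F1. The free 4-OH is silylated in preference to the hydrogen-bonded 2-OH (TBSCl, imidazole, CH2Cl2) to give 1-{4-[(tert-butyldimethylsilyl)oxy]-2-hydroxy-3-(3-methylbut-2-en-1-yl)phenyl}ethan-1-one F2. The chelated 2-OH is then methylated under neutral conditions (MeI, Ag2O, CH2Cl2, 40 °C) to 1-{4-[(tert-butyldimethylsilyl)oxy]-2-methoxy-3-(3-methylbut-2-en-1-yl)phenyl}ethan-1-one F3. The enolate made from F3 with LiN(i-Pr)2 (THF, −78 °C) adds to aldehyde 12 and should give 20, from which steps 12 and 13 follow unchanged.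

2. Step 2. The ketene acetal, once formed, may attack the dimethoxycarbenium ion still present (self-condensation), or it may be hydrolysed back to the methyl ester during isolation. The later C-acylation of step 3 depends on clean material. The fallback sets out from 6 and returns at 7; it introduces the prenyl group by cross-coupling, not through a substituted ketene acetal. Acetyl chloride 6 acylates commercial 1,1-dimethoxyethene (Et3N, Et2O, 0 °C) to 4,4-dimethoxybut-3-en-2-one F4. Iodination at the nucleophilic C3 (I2, pyridine, CH2Cl2, 0 °C) gives 3-iodo-4,4-dimethoxybut-3-en-2-one F5. Stille coupling of F5 with tributyl(3-methylbut-2-en-1-yl)stannane (Pd2(dba)3, AsPh3, CuI, DMF, 25–50 °C) should give 7, which re-enters at step 4.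

3. Step 9. Methanol or hydroxide may add in conjugate fashion to the freed ethynyl ketone, or the basic medium may cause loss of the β-silyloxy group or of the TES ether. The fallback sets out from 12 and returns at 17; it never places silicon on the alkyne. The lithium enolate of N-methoxy-N-methylacetamide (LiN(i-Pr)2, THF, −78 °C) adds to 12 to give rac-3-hydroxy-N-methoxy-N-methyl-3-{3-(3-methylbut-2-en-1-yl)-4-[(triisopropylsilyl)oxy]phenyl}propanamide F6. Silylation (TESOTf, 2,6-lutidine, CH2Cl2, −78 °C) gives rac-N-methoxy-N-methyl-3-{3-(3-methylbut-2-en-1-yl)-4-[(triisopropylsilyl)oxy]phenyl}-3-[(triethylsilyl)oxy]propanamide F7. Addition of HC≡CMgBr to this Weinreb amide (THF, 0 °C, inverse quench into cold aqueous NaHSO4) should give 17 directly.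

Further compounds
F1 | step 10 | 1-[2,4-dihydroxy-3-(3-methylbut-2-en-1-yl)phenyl]ethan-1-one | CC(=O)c1ccc(O)c(CC=C(C)C)c1O
F2 | step 10 | 1-{4-[(tert-butyldimethylsilyl)oxy]-2-hydroxy-3-(3-methylbut-2-en-1-yl)phenyl}ethan-1-one | CC(=O)c1ccc(O[Si](C)(C)C(C)(C)C)c(CC=C(C)C)c1O
F3 | step 10 | 1-{4-[(tert-butyldimethylsilyl)oxy]-2-methoxy-3-(3-methylbut-2-en-1-yl)phenyl}ethan-1-one | COc1c(C(C)=O)ccc(O[Si](C)(C)C(C)(C)C)c1CC=C(C)C
F4 | step 2 | 4,4-dimethoxybut-3-en-2-one | CC(=O)C=C(OC)OC
F5 | step 2 | 3-iodo-4,4-dimethoxybut-3-en-2-one | CC(=O)C(I)=C(OC)OC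
F6 | step 9 | rac-3-hydroxy-N-methoxy-N-methyl-3-{3-(3-methylbut-2-en-1-yl)-4-[(triisopropylsilyl)oxy]phenyl}propanamide | CON(C)C(=O)CC(O)c1ccc(O[Si](C(C)C)(C(C)C)C(C)C)c(CC=C(C)C)c1
F7 | step 9 | rac-N-methoxy-N-methyl-3-{3-(3-methylbut-2-en-1-yl)-4-[(triisopropylsilyl)oxy]phenyl}-3-[(triethylsilyl)oxy]propanamide | CON(C)C(=O)CC(O[Si](CC)(CC)CC)c1ccc(O[Si](C(C)C)(C(C)C)C(C)C)c(CC=C(C)C)c1
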